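**Retrosynthetic overview**
1. Shimalactone B ⇒ O‑TBS ether 35 ⇒ tertiary allylic alcohol 34: the oxabicyclo[2.2.1]heptane is closed last (C‑15–C‑18) by palladium‑catalysed dehydrative allylic alkylation of the β‑ketolactone.
2. 34 ⇒ alkenyl iodide 22 + acetyl β‑ketolactone 30 (C‑14–C‑15 by organocerium addition); 30 ⇒ Evans anti‑aldol dipropionate.
3. 22 ⇒ C‑12 ketone 16 (one‑carbon homologation, alkyne, carboalumination); C‑4/C‑5 ⇒ exo‑face aldol of a cyclobutanone enolate with tiglaldehyde.
4. Key disconnection: bicyclo[4.2.0]octane core ⇒ catalytic enantioselective Diels–Alder reaction of 2‑methylcyclobutenone with a 1‑silyloxydiene. No 8π/6π electrocyclization is used; the ring configuration is set by the catalyst and relayed to C‑5, C‑4 and C‑12.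
5. Ring order: cyclobutane (ketene [2+2]) → six‑membered ring (Diels–Alder) → cyclohexadiene (1,4‑elimination) → δ‑lactone (separate fragment) → oxabicycle (last).

Assumption: atom labels C‑1 to C‑20 follow the target chain (C‑1 butenyl CH3, C‑4 carbinol, C‑5/C‑6/C‑11/C‑12 cyclobutane, C‑7 to C‑10 diene, C‑13=C‑14 linking alkene, C‑15 bridge carbon, C‑16 CH–O, C‑17 lactone C=O, C‑18 bridgehead C–CH3, C‑19 ketone, C‑20 CH–CH3); the catalyst antipode in step 4 is the one that gives 8 as drawn.

Step 1
Reactants: 1 propanoyl chloride; 2 ethyl vinyl ether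
Product: 4 3-ethoxy-2-methylcyclobutan-1-one, via methylketene 3 (not isolated)
Conditions: Et3N, excess 2, hexane, 60 °C, slow addition of 1
Reagents that add atoms: none
Why: Dehydrochlorination gives methylketene, which undergoes a ketene–enol ether [2+2] cycloaddition with the carbonyl carbon bonding to the CH2 terminus of the vinyl ether; the racemic cis/trans mixture does not matter because both stereocentres are lost in step 2.

Step 2
Reactants: 4 3-ethoxy-2-methylcyclobutan-1-one
Product: 5 2-methylcyclobut-2-en-1-one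
Conditions: 4-methylbenzenesulfonic acid (5 mol %), CH2Cl2, 40 °C; bulb-to-bulb distillation, kept as a cold solution
Reagents that add atoms: none
Why: Acid-catalysed β-elimination of ethanol through the more substituted enol gives the conjugated, more substituted cyclobutenone.

Step 3
Reactants: 6 (E)-2-methylpent-2-enal
Product: 7 tert-butyl(dimethyl){[(1E,3E)-2-methylpenta-1,3-dien-1-yl]oxy}silane
Conditions: TBSOTf, Et3N, Et2O, 0 °C to rt
Reagents that add atoms: tert-butyldimethylsilyl trifluoromethanesulfonate, CC(C)(C)[Si](C)(C)OS(=O)(=O)C(F)(F)F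
Why: O-silylation of the enal followed by γ-deprotonation (silyl dienol ether formation) gives the extended (1E,3E)-dienol ether.

Step 4
Reactants: 5 2-methylcyclobut-2-en-1-one; 7 silyloxydiene
Product: 9 5-hydroxy-2,4,6-trimethylbicyclo[4.2.0]oct-3-en-7-one (cis-fused endo adduct; C-6 and C-11 as in the target), via silyl ether adduct 8 (not isolated)
Conditions: 1-(2-methylphenyl)-3,3-diphenyltetrahydro-1H,3H-pyrrolo[1,2-c][1,3,2]oxazaborole (20 mol %, the enantiomer that delivers 8), HN(SO2CF3)2 (16 mol %), CH2Cl2, −78 to −40 °C; then HF·pyridine, THF, 0 °C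
Reagents that add atoms: none
Why: Proposed new method: the Lewis-acid-bound, strain-activated 2-methylcyclobutenone undergoes an endo, "ortho"-regioselective Diels–Alder reaction with the 1-silyloxydiene (siloxy terminus C-10 bonds to the α-carbon C-11, methyl-bearing terminus C-7 to the β-carbon C-6), the chiral oxazaborolidinium cation shielding one enone face and so fixing C-6 and C-11; the closest known reactions are the thermal and ZnCl2-promoted Diels–Alder reactions of cyclobutenone and oxazaborolidinium-catalysed Diels–Alder reactions of cyclic enones with silyloxydienes, and buffered fluoride then frees the C-10 alcohol.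

Step 5
Reactants: 9 hydroxy ketone
Product: 10 2,4,6-trimethyl-7-oxobicyclo[4.2.0]oct-3-en-5-yl 2,2-dimethylpropanoate
Conditions: pivaloyl chloride, pyridine, 4-(dimethylamino)pyridine (10 mol %), CH2Cl2, 40 °C
Reagents that add atoms: pivaloyl chloride, CC(C)(C)C(Cl)=O
Why: Acylation gives an allylic ester with no α-hydrogen, which survives the enolate chemistry and later serves as the leaving group for diene formation.

Step 6
Reactants: 10 pivalate ketone
Product: 12 2,4,6,8-tetramethyl-7-oxobicyclo[4.2.0]oct-3-en-5-yl 2,2-dimethylpropanoate (C-5 methyl exo as major epimer), via lithium enolate 11 (not isolated)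
Conditions: LiN(iPr)2, THF, −78 °C; then MeI, −78 to −40 °C
Reagents that add atoms: iodomethane, CI
Why: Kinetic enolate alkylation at C-5, the only enolizable position; the C-5 configuration is reset in step 7.

Step 7
Reactants: 12 methyl ketone; 13 (E)-2-methylbut-2-enal (tiglaldehyde)
Product: 15 8-[(E)-1-hydroxy-2-methylbut-2-en-1-yl]-2,4,6,8-tetramethyl-7-oxobicyclo[4.2.0]oct-3-en-5-yl 2,2-dimethylpropanoate (side chain exo and methyl endo at C-5; C-4 as in the target), via lithium enolate 14 (not isolated)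
Conditions: LiN(iPr)2, THF, −78 °C; then 13, −78 °C; AcOH quench at −78 °C
Reagents that add atoms: none
Why: Aldol addition through a Zimmerman–Traxler chair: the aldehyde approaches the convex exo face, which puts the carbinol chain exo and the methyl endo at C-5, and the ring-fixed enolate geometry (methyl cis to O–Li) gives the methyl/hydroxyl syn relationship that is the C-4 configuration of the target.

Step 8
Reactants: 15 aldol adduct
Product: 16 TBS ether of 15
Conditions: TBSOTf, 2,6-lutidine, CH2Cl2, −78 to 0 °C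
Reagents that add atoms: tert-butyldimethylsilyl trifluoromethanesulfonate, CC(C)(C)[Si](C)(C)OS(=O)(=O)C(F)(F)F
Why: Silylation under non-basic conditions protects the hindered aldol against retro-aldol cleavage.

Step 9
Reactants: 16 silylated ketone
Product: 18 7-formyl derivative (C-12 aldehyde; epimers at C-12 with the drawn one as the thermodynamic epimer), via methyl enol ether 17 (not isolated)
Conditions: (methoxymethyl)triphenylphosphonium chloride, KN(SiMe3)2, THF, 0 °C to rt; then 0.5 M aq. HCl, THF, 0 °C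
Reagents that add atoms: (methoxymethyl)triphenylphosphonium chloride, COC[P+](c1ccccc1)(c1ccccc1)c1ccccc1.[Cl-]; water, O
Why: Wittig methoxymethylenation of the strained, electrophilic cyclobutanone and enol ether hydrolysis give the one-carbon-homologated aldehyde; the C-12 epimers are funnelled to the epimer with the formyl group trans to the bulky C-5 side chain in step 11.

Step 10
Reactants: 18 aldehyde pivalate
Product: 19 8-[(E)-1-(tert-butyldimethylsilyloxy)-2-methylbut-2-en-1-yl]-2,4,6,8-tetramethylbicyclo[4.2.0]octa-2,4-diene-7-carbaldehyde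
Conditions: Pd(PPh3)4 (10 mol %), 1,4-dioxane, 70 °C
Reagents that add atoms: none
Why: Tsuji-type 1,4-elimination: zerovalent palladium ionizes the allylic pivalate with inversion and the only β-hydrogen, C-7–H, is syn to the metal (it is trans to the ester because the diene was E,E), so β-hydride elimination gives the cyclohexa-1,3-diene alone.

Step 11
Reactants: 19 diene aldehyde
Product: 20 7-ethynyl-8-[(E)-1-(tert-butyldimethylsilyloxy)-2-methylbut-2-en-1-yl]-2,4,6,8-tetramethylbicyclo[4.2.0]octa-2,4-diene (C-12 as in the target)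
Conditions: dimethyl (1-diazo-2-oxopropyl)phosphonate, K2CO3, MeOH, 0 °C to rt
Reagents that add atoms: dimethyl (1-diazo-2-oxopropyl)phosphonate, COP(=O)(OC)C(=[N+]=[N-])C(C)=O
Why: Ohira–Bestmann (Seyferth–Gilbert) homologation; carbonate in methanol equilibrates the aldehyde α-centre to the epimer trans to the C-5 side chain before the irreversible alkyne formation, which sets C-12.

Step 12
Reactants: 20 alkyne
Product: 22 7-[(E)-1-iodoprop-1-en-2-yl] diene (alkenyl iodide), via alkenylalane 21 (not isolated)
Conditions: AlMe3 (3 equiv), Cp2ZrCl2 (25 mol %), CH2Cl2, 0 °C to rt; then I2, THF, −30 °C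
Reagents that add atoms: trimethylaluminium, C[Al](C)C; iodine, II
Why: Negishi zirconium-catalysed syn-carboalumination places the methyl on the internal carbon (C-13) and iodinolysis with retention gives the (E)-alkenyl iodide.

Step 13
Reactants: 23 (R)-4-benzyl-3-propanoyl-1,3-oxazolidin-2-one; 1 propanoyl chloride
Product: 25 (R)-4-benzyl-3-[(S)-2-methyl-3-oxopentanoyl]-1,3-oxazolidin-2-one, via lithium enolate 24 (not isolated)
Conditions: LiN(iPr)2, THF, −78 °C; then 1, −78 °C
Reagents that add atoms: none
Why: C-acylation of the chelated (Z)-imide enolate on the face opposite the benzyl group gives the (2S)-β-ketoimide, which is configurationally stable because allylic 1,3-strain blocks enolization at C-2.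

Step 14
Reactants: 25 β-ketoimide; 26 methacrolein
Product: 28 (R)-4-benzyl-3-[(2S,4R,5S)-5-hydroxy-2,4,6-trimethyl-3-oxohept-6-enoyl]-1,3-oxazolidin-2-one, via boron enolate 27 (not isolated)
Conditions: Cy2BCl, Me2NEt, Et2O, 0 °C; then 26, −78 to −20 °C; then H2O2, MeOH, pH 7 buffer
Reagents that add atoms: none
Why: Evans anti-aldol of the (E)-boron enolate through a chair transition state gives the 4,5-anti relationship, and the C-2 centre directs the aldehyde to the face away from the imide carbonyl (2,4-anti), which sets the future C-20 and C-16.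

Step 15
Reactants: 28 aldol adduct
Product: 29 (R)-4-benzyl-3-[(2S,4R,5S)-5-hydroxy-2,4-dimethyl-3,6-dioxoheptanoyl]-1,3-oxazolidin-2-one
Conditions: O3, CH2Cl2/MeOH, −78 °C; then Me2S
Reagents that add atoms: ozone, [O-][O+]=O
Why: Ozonolysis of the 1,1-disubstituted alkene gives the methyl ketone; the β-ketoimide is not enolized and is left alone.

Step 16
Reactants: 29 hydroxy triketone imide
Product: 30 (5R,6S)-6-acetyl-3,5-dimethyloxane-2,4-dione (C-18 epimers and enol form)
Conditions: Et3N (20 mol %), 4-(dimethylamino)pyridine (10 mol %), CH2Cl2, 0 °C to rt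
Reagents that add atoms: none
Why: Lactonization by intramolecular acyl transfer of the δ-hydroxyl onto the activated imide releases the auxiliary; C-16 and C-20 are kept and the now labile C-18 is reset in step 18.

Step 17
Reactants: 22 alkenyl iodide; 30 acetyl β-ketolactone
Product: 34 tertiary allylic alcohol (C-15 carbinol epimers), via alkenyllithium 31 (not isolated), via alkenylcerium dichloride 32 (not isolated), via lithium enolate 33 (not isolated)
Conditions: 22, t-BuLi (2.1 equiv), Et2O, −78 °C; CeCl3, THF, −78 °C; then 30 pre-treated with LiN(SiMe3)2 (1.05 equiv, THF, −78 °C); −78 to −40 °C; AcOH quench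
Reagents that add atoms: none
Why: Iodine–lithium exchange with retention and organocerium 1,2-addition to the methyl ketone form the C-14–C-15 bond while the β-ketolactone is masked in the flask as its enolate; the new carbinol centre is ionized in step 18 and so its configuration does not matter.

Step 18
Reactants: 34 tertiary allylic alcohol
Product: 35 O-TBS-shimalactone B
Conditions: Pd(PPh3)4 (10 mol %), THF, 45 °C
Reagents that add atoms: none
Why: Proposed new method: zerovalent palladium ionizes the tertiary allylic alcohol (activated by the acidic β-ketolactone, pKa about 5) to a π-allyl complex spanning C-13 to C-15, and the tethered enolate carbon C-18 attacks the near terminus C-15 in a 5-exo sense (the only ring size within reach), creating the quaternary centres C-15 and C-18 and the bridged lactone while the bulky cyclobutyl group stays syn on the allyl unit so that C-13=C-14 stays E; C-18 is fixed by the bridge and C-15 by the tether conformation that puts the alkenyl arm over the ketone bridge and the methyl over the lactone bridge, the sense known from the acid-mediated cationic closure of this ring system; the closest known reactions are Tsuji–Trost allylations of acidic 1,3-dicarbonyl compounds with free allylic alcohols and intramolecular 5-exo allylic alkylations.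

Step 19
Reactants: 35 O-TBS-shimalactone B
Product: 36 shimalactone B
Conditions: HF·pyridine, pyridine, THF, 0 °C to rt
Reagents that add atoms: none
Why: Fluoride-mediated desilylation under buffered, non-basic conditions frees the C-4 alcohol without opening the strained β-ketolactone.

**Compound list**
1 | propanoyl chloride | CCC(Cl)=O | starting material
2 | ethyl vinyl ether | C=COCC | starting material
3 | methylketene (not isolated) | CC=C=O | intermediate
4 | 3-ethoxy-2-methylcyclobutan-1-one (racemic cis/trans mixture) | CCOC1CC(=O)C1C | intermediate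
5 | 2-methylcyclobut-2-en-1-one | CC1=CCC1=O | intermediate
6 | (E)-2-methylpent-2-enal | CC/C=C(\C)C=O | starting material
7 | tert-butyl(dimethyl){[(1E,3E)-2-methylpenta-1,3-dien-1-yl]oxy}silane | C/C=C/C(C)=C/O[Si](C)(C)C(C)(C)C | intermediate
8 | 5-(tert-butyldimethylsilyloxy)-2,4,6-trimethylbicyclo[4.2.0]oct-3-en-7-one, cis-fused endo adduct, 2-methyl and 5-siloxy on the ring face that carries the cyclobutanone (not isolated) | O=C1C[C@@H]2[C@H](C)C=C(C)[C@H](O[Si](C)(C)C(C)(C)C)[C@]12C | intermediate
9 | 5-hydroxy-2,4,6-trimethylbicyclo[4.2.0]oct-3-en-7-one, same configuration as 8 | O=C1C[C@@H]2[C@H](C)C=C(C)[C@H](O)[C@]12C | intermediate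
10 | 2,4,6-trimethyl-7-oxobicyclo[4.2.0]oct-3-en-5-yl 2,2-dimethylpropanoate | O=C1C[C@@H]2[C@H](C)C=C(C)[C@H](OC(=O)C(C)(C)C)[C@]12C | intermediate
11 | lithium enolate of 10, C-5=C-12–OLi (not isolated) | [Li]OC1=C[C@@H]2[C@H](C)C=C(C)[C@H](OC(=O)C(C)(C)C)[C@]12C | intermediate
12 | 2,4,6,8-tetramethyl-7-oxobicyclo[4.2.0]oct-3-en-5-yl 2,2-dimethylpropanoate, C-5 methyl exo | O=C1[C@@H](C)[C@@H]2[C@H](C)C=C(C)[C@H](OC(=O)C(C)(C)C)[C@]12C | intermediate
13 | (E)-2-methylbut-2-enal (tiglaldehyde) | C/C=C(\C)C=O | starting material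
14 | lithium enolate of 12 (not isolated) | [Li]OC1=C(C)[C@@H]2[C@H](C)C=C(C)[C@H](OC(=O)C(C)(C)C)[C@]12C | intermediate
15 | aldol adduct: 12 carrying at C-5 an exo (E)-1-hydroxy-2-methylbut-2-en-1-yl group and an endo methyl, C-4 and C-5 as in the target | C/C=C(\C)[C@@H](O)[C@@]1(C)[C@@H]2[C@H](C)C=C(C)[C@H](OC(=O)C(C)(C)C)[C@]2(C)C1=O | intermediate
16 | TBS ether of 15 | C/C=C(\C)[C@@H](O[Si](C)(C)C(C)(C)C)[C@@]1(C)[C@@H]2[C@H](C)C=C(C)[C@H](OC(=O)C(C)(C)C)[C@]2(C)C1=O | intermediate
17 | C-12 methoxymethylidene enol ether of 16, E/Z mixture (not isolated) | C/C=C(\C)[C@@H](O[Si](C)(C)C(C)(C)C)[C@@]1(C)[C@@H]2[C@H](C)C=C(C)[C@H](OC(=O)C(C)(C)C)[C@]2(C)C1=COC | intermediate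
18 | C-12 aldehyde (7-formyl pivalate), formyl cis to the six-membered ring and trans to the C-5 side chain | C/C=C(\C)[C@@H](O[Si](C)(C)C(C)(C)C)[C@@]1(C)[C@@H]2[C@H](C)C=C(C)[C@H](OC(=O)C(C)(C)C)[C@]2(C)[C@@H]1C=O | intermediate
19 | 8-[(E)-1-(tert-butyldimethylsilyloxy)-2-methylbut-2-en-1-yl]-2,4,6,8-tetramethylbicyclo[4.2.0]octa-2,4-diene-7-carbaldehyde | C/C=C(\C)[C@@H](O[Si](C)(C)C(C)(C)C)[C@@]1(C)[C@@H]2C(C)=CC(C)=C[C@]2(C)[C@@H]1C=O | intermediate
20 | 7-ethynyl analogue of 19 (terminal alkyne at C-12) | C/C=C(\C)[C@@H](O[Si](C)(C)C(C)(C)C)[C@@]1(C)[C@@H]2C(C)=CC(C)=C[C@]2(C)[C@@H]1C#C | intermediate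
21 | (E)-alkenyl(dimethyl)alane from 20 (not isolated) | C/C=C(\C)[C@@H](O[Si](C)(C)C(C)(C)C)[C@@]1(C)[C@@H]2C(C)=CC(C)=C[C@]2(C)[C@@H]1/C(C)=C/[Al](C)C | intermediate
22 | (E)-alkenyl iodide, C-12–C(CH3)=CH–I | C/C=C(\C)[C@@H](O[Si](C)(C)C(C)(C)C)[C@@]1(C)[C@@H]2C(C)=CC(C)=C[C@]2(C)[C@@H]1/C(C)=C/I | intermediate
23 | (R)-4-benzyl-3-propanoyl-1,3-oxazolidin-2-one | CCC(=O)N1[C@H](Cc2ccccc2)COC1=O | starting material
24 | lithium (Z)-enolate of 23 (not isolated) | C/C=C(\O[Li])N1[C@H](Cc2ccccc2)COC1=O | intermediate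
25 | (R)-4-benzyl-3-[(S)-2-methyl-3-oxopentanoyl]-1,3-oxazolidin-2-one | CCC(=O)[C@H](C)C(=O)N1[C@H](Cc2ccccc2)COC1=O | intermediate
26 | methacrolein (2-methylprop-2-enal) | C=C(C)C=O | starting material
27 | (E)-dicyclohexylboron enolate of 25 (not isolated) | C/C=C(/OB(C1CCCCC1)C1CCCCC1)[C@H](C)C(=O)N1[C@H](Cc2ccccc2)COC1=O | intermediate
28 | (R)-4-benzyl-3-[(2S,4R,5S)-5-hydroxy-2,4,6-trimethyl-3-oxohept-6-enoyl]-1,3-oxazolidin-2-one | C=C(C)[C@@H](O)[C@@H](C)C(=O)[C@H](C)C(=O)N1[C@H](Cc2ccccc2)COC1=O | intermediate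
29 | (R)-4-benzyl-3-[(2S,4R,5S)-5-hydroxy-2,4-dimethyl-3,6-dioxoheptanoyl]-1,3-oxazolidin-2-one | CC(=O)[C@@H](O)[C@@H](C)C(=O)[C@H](C)C(=O)N1[C@H](Cc2ccccc2)COC1=O | intermediate
30 | (5R,6S)-6-acetyl-3,5-dimethyloxane-2,4-dione (C-3 epimers, enol tautomer) | CC(=O)[C@H]1OC(=O)C(C)C(=O)[C@@H]1C | intermediate
31 | (E)-alkenyllithium from 22 (not isolated) | C/C=C(\C)[C@@H](O[Si](C)(C)C(C)(C)C)[C@@]1(C)[C@@H]2C(C)=CC(C)=C[C@]2(C)[C@@H]1/C(C)=C/[Li] | intermediate
32 | (E)-alkenylcerium dichloride (not isolated) | C/C=C(\C)[C@@H](O[Si](C)(C)C(C)(C)C)[C@@]1(C)[C@@H]2C(C)=CC(C)=C[C@]2(C)[C@@H]1/C(C)=C/[Ce](Cl)Cl | intermediate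
33 | lithium enolate of 30 (not isolated) | CC(=O)[C@H]1OC(=O)C(C)=C(O[Li])[C@@H]1C | intermediate
34 | tertiary allylic alcohol: 22 with iodine replaced by C(CH3)(OH) carrying the (5R,6S)-3,5-dimethyl-2,4-dioxooxan-6-yl ring; C-15 epimers | C/C=C(\C)[C@@H](O[Si](C)(C)C(C)(C)C)[C@@]1(C)[C@@H]2C(C)=CC(C)=C[C@]2(C)[C@@H]1/C(C)=C/C(C)(O)[C@H]1OC(=O)C(C)C(=O)[C@@H]1C | intermediate
35 | O-TBS-shimalactone B | C/C=C(\C)[C@@H](O[Si](C)(C)C(C)(C)C)[C@@]1(C)[C@@H]2C(C)=CC(C)=C[C@]2(C)[C@@H]1/C(C)=C/[C@]1(C)[C@H]2OC(=O)[C@]1(C)C(=O)[C@@H]2C | intermediate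
36 | shimalactone B | C/C=C(\C)[C@@H](O)[C@@]1(C)[C@@H]2C(C)=CC(C)=C[C@]2(C)[C@@H]1/C(C)=C/[C@]1(C)[C@H]2OC(=O)[C@]1(C)C(=O)[C@@H]2C | target

**Totals**
Total step count: 19. Longest linear sequence: 14 steps (1, 2, 4 to 12, 17 to 19).

**Steps most likely to fail, with fallbacks**

Step 4 (enantioselective cyclobutenone Diels–Alder). The ee or the catalyst turnover with the α-methyl enone may be poor. The fallback sets out from 5 and 7 and comes back at 9, replacing asymmetric catalysis by classical resolution. The ZnCl2-promoted cycloaddition in CH2Cl2 at −40 °C gives the racemic adduct, in which 8 is accompanied by the enantiomeric silyl ether F1. HF·pyridine then gives racemic alcohol, in which 9 is accompanied by the enantiomeric alcohol F2. Esterification with (S)-2-methoxy-2-phenylacetic acid (dicyclohexylcarbodiimide, 4-(dimethylamino)pyridine) gives two separable esters, the (S)-O-methylmandelate of 9 F3 and the (S)-O-methylmandelate of ent-9 F4. Chromatography and methanolysis of the first one (K2CO3, MeOH, 0 °C) return enantiopure 9.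

Step 9 (Wittig homologation of the doubly neopentyl cyclobutanone). The ylide may fail to add or may enolize nothing yet cleave the ester. The fallback sets out from 16 and comes back at 18, going through an alkene instead of an enol ether. Methylenation with Cp2Ti(CH2)ClAlMe2 in THF/pyridine at −40 to 0 °C gives the C-12 methylidene compound F5. Chemoselective hydroboration of this 1,1-disubstituted alkene with 9-borabicyclo[3.3.1]nonane and NaBO3 oxidation give the primary alcohol F6. Dess–Martin oxidation then gives aldehyde 18, whose C-12 epimers are equilibrated in step 11 as before.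

Step 18 (palladium-catalysed closure of the oxabicycle). Ionization of the free tertiary alcohol may be slow, or β-hydride elimination to dienes may compete. The fallback sets out from 34 and comes back at 35, using a cationic Mukaiyama-type closure instead of a π-allyl complex. Me3SiOTf and 2,6-lutidine in CH2Cl2 at −78 °C give the bis(trimethylsilyl) derivative F7 (tertiary silyl ether plus silyl enol ether of the β-ketolactone). A catalytic amount of Me3SiOTf at −78 °C then ionizes the tertiary allylic silyl ether, and the silyl enol ether carbon C-18 captures the allyl cation at C-15 to give 35.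

**Further compounds**
F1 | step 4 | enantiomer of silyl ether 8 (not isolated) | O=C1C[C@H]2[C@@H](C)C=C(C)[C@@H](O[Si](C)(C)C(C)(C)C)[C@@]12C
F2 | step 4 | enantiomer of alcohol 9 | O=C1C[C@H]2[C@@H](C)C=C(C)[C@@H](O)[C@@]12C
F3 | step 4 | (S)-2-methoxy-2-phenylacetate of 9 | O=C1C[C@@H]2[C@H](C)C=C(C)[C@H](OC(=O)[C@@H](OC)c3ccccc3)[C@]12C
F4 | step 4 | (S)-2-methoxy-2-phenylacetate of ent-9 | O=C1C[C@H]2[C@@H](C)C=C(C)[C@@H](OC(=O)[C@@H](OC)c3ccccc3)[C@@]12C
F5 | step 9 | C-12 methylidene analogue of 16 | C/C=C(\C)[C@@H](O[Si](C)(C)C(C)(C)C)[C@@]1(C)[C@@H]2[C@H](C)C=C(C)[C@H](OC(=O)C(C)(C)C)[C@]2(C)C1=C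
F6 | step 9 | C-12 hydroxymethyl compound | C/C=C(\C)[C@@H](O[Si](C)(C)C(C)(C)C)[C@@]1(C)[C@@H]2[C@H](C)C=C(C)[C@H](OC(=O)C(C)(C)C)[C@]2(C)[C@@H]1CO
F7 | step 18 | bis(trimethylsilyl) derivative of 34 (C-15 silyl ether, C-19 silyl enol ether) | C/C=C(\C)[C@@H](O[Si](C)(C)C(C)(C)C)[C@@]1(C)[C@@H]2C(C)=CC(C)=C[C@]2(C)[C@@H]1/C(C)=C/C(C)(O[Si](C)(C)C)[C@H]1OC(=O)C(C)=C(O[Si](C)(C)C)[C@@H]1C
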